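Ring C of the flavone is cut at C4a–C4, C4–C3 and O1–C2. This works because C4, bonded only to C4a, C3 and its own oxygen, is a one-carbon unit that CO can supply, and because O1 is carried by C8a, the ring A atom between C4a and the biaryl carbon C8. One palladium-catalysed carbonylative annulation thus welds an iodophenol, CO and 4-ethynylanisole into the complete 8-arylflavone. The precursor is the preassembled ring A–ring B biaryl: a single free hydroxyl (future O1), iodine at the future C4a, methoxy groups at future C5 and C7, and ring B bearing an isopropyl ether and a dioxolane-masked aldehyde. That aldehyde later gives the (2S)-flavanone via a chalcone closed enzymatically.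

Key step: step 7

Assumption: the biaryl axis between ring B (the 2-aryl ring of the flavanone) and flavone C8 has three ortho substituents and no descriptor in the target, so it is taken as freely rotating and flavanone C2 as the only stereogenic element. The isomerase of step 12 is a recombinant catalyst, not a starting material.

Step 1
Reactants: 1 3,5-dimethoxyphenol
Product: 2 3,5-dimethoxyphenyl N,N-diethylcarbamate
Conditions: ClCONEt2, K2CO3, MeCN, reflux
Reagents that add atoms: N,N-diethylcarbamoyl chloride, CCN(CC)C(=O)Cl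
Why: O-Carbamoylation of the phenoxide installs the strongest oxygen-based directing group for the two ortho-metalations that follow.

Step 2
Reactants: 3 3-bromo-4-hydroxybenzaldehyde
Product: 4 3-bromo-4-isopropoxybenzaldehyde
Conditions: i-PrBr, K2CO3, DMF, 70 °C
Reagents that add atoms: 2-bromopropane, CC(C)Br
Why: Williamson ether synthesis on an acidic para-formylphenol gives an isopropyl ether that has no benzylic C–H for s-BuLi to attack, withstands KOH and the amine/CO medium, and later falls to BCl3 without loss of unchelated methyl ethers.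

Step 3
Reactants: 4 3-bromo-4-isopropoxybenzaldehyde
Product: 5 2-(3-bromo-4-isopropoxyphenyl)-1,3-dioxolane
Conditions: HOCH2CH2OH, p-TsOH (cat.), toluene, reflux, Dean–Stark trap
Reagents that add atoms: ethylene glycol, OCCO
Why: Acid-catalysed acetalisation with azeotropic removal of water masks the aldehyde against the organometallic reagents of steps 4 and 5 and the amine of step 7.

Step 4
Reactants: 2 3,5-dimethoxyphenyl N,N-diethylcarbamate; 5 2-(3-bromo-4-isopropoxyphenyl)-1,3-dioxolane
Product: 8 2-[5-(1,3-dioxolan-2-yl)-2-isopropoxyphenyl]-3,5-dimethoxyphenyl N,N-diethylcarbamate, via C2-aryllithium 6 (not isolated), via arylzinc chloride 7 (not isolated)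
Conditions: 2, s-BuLi, TMEDA, THF, −78 °C; ZnCl2, −78 °C to rt; then 5, Pd(OAc)2 (2 mol %), SPhos (4 mol %), THF, 60 °C
Reagents that add atoms: none
Why: Directed ortho-metalation followed by Negishi coupling: the carbamate and the neighbouring methoxy group jointly direct s-BuLi to C2 rather than to C4 between the two methoxy groups, exchange to zinc blocks the anionic ortho-Fries shift on warming and avoids a protodeboronation-prone 2,6-dioxygenated boronate, and SPhos-ligated palladium is a proven catalyst for biaryls with three ortho substituents.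

Step 5
Reactants: 8 2-[5-(1,3-dioxolan-2-yl)-2-isopropoxyphenyl]-3,5-dimethoxyphenyl N,N-diethylcarbamate
Product: 10 2-[5-(1,3-dioxolan-2-yl)-2-isopropoxyphenyl]-6-iodo-3,5-dimethoxyphenyl N,N-diethylcarbamate, via C6-aryllithium 9 (not isolated)
Conditions: s-BuLi, TMEDA, THF, −78 °C; I2, THF, −78 °C to rt
Reagents that add atoms: iodine, II
Why: A second directed ortho-metalation takes the only position still ortho to the carbamate, again flanked by a methoxy group, faster than C4 or any ring B position at −78 °C (where the ortho-Fries shift is frozen), so the iodine quench places the halogen unambiguously at the future C4a, which electrophilic iodination of the free phenol could not guarantee.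

Step 6
Reactants: 10 2-[5-(1,3-dioxolan-2-yl)-2-isopropoxyphenyl]-6-iodo-3,5-dimethoxyphenyl N,N-diethylcarbamate
Product: 11 2-[5-(1,3-dioxolan-2-yl)-2-isopropoxyphenyl]-6-iodo-3,5-dimethoxyphenol
Conditions: Cp2Zr(H)Cl (3 equiv), THF, rt; H2O
Reagents that add atoms: none
Why: Reductive cleavage of the aryl O-carbamate (hydrozirconation of the carbamate carbonyl, then collapse to aryloxide and formamide) is a mild method suited to hindered metalation products and spares the aryl iodide, which LiAlH4 would endanger, as well as the acetal and the ethers.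

Step 7
Reactants: 11 2-[5-(1,3-dioxolan-2-yl)-2-isopropoxyphenyl]-6-iodo-3,5-dimethoxyphenol; 12 4-ethynylanisole
Product: 15 8-[5-(1,3-dioxolan-2-yl)-2-isopropoxyphenyl]-5,7-dimethoxy-2-(4-methoxyphenyl)-4H-chromen-4-one, via hydroxyaryl ynone 13 (not isolated), via diethylamino enone 14 (not isolated)
Conditions: PdCl2(PPh3)2 (5 mol %), CO (20 bar), Et2NH, 100 °C, no copper salt
Reagents that add atoms: carbon monoxide, [C-]#[O+]
Why: The cycle starts with oxidative addition of the hindered C–I bond of 11 to zerovalent palladium generated in situ from PdCl2(PPh3)2; migratory insertion of CO then furnishes an aroylpalladium iodide (divalent palladium), which takes up the amine-deprotonated alkyne 12 and releases ynone 13 by reductive elimination, forging C4a–C4 and C4–C3. Diethylamine next adds to the alkyne carbon remote from the carbonyl group to give enaminone 14, and the adjacent phenol replaces the amine by addition–elimination, forging O1–C2. The closest known reaction type is the carbonylative Sonogashira-type annulation of 2-iodophenols with terminal arylacetylenes in a secondary amine, an established flavone synthesis. The one new ring, pyranone ring C, closes in the 6-endo mode (6-endo-trig on 14), because the amine makes the future C2 the only electrophilic carbon and so shuts off the 5-exo-dig attack that would lead to an aurone. No stereocentre is created. The step needs carbonylative over direct alkynylation, secured by CO pressure and the absence of copper, and 8-aryl over 6-aryl regiochemistry, secured because 11 has a single hydroxyl lying between the iodinated carbon and the biaryl carbon, while the other neighbour of iodine is a methyl ether.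

Step 8
Reactants: 15 8-[5-(1,3-dioxolan-2-yl)-2-isopropoxyphenyl]-5,7-dimethoxy-2-(4-methoxyphenyl)-4H-chromen-4-one
Product: 16 3-[5,7-dimethoxy-2-(4-methoxyphenyl)-4-oxo-4H-chromen-8-yl]-4-isopropoxybenzaldehyde
Conditions: 1 M HCl, THF, rt
Reagents that add atoms: water, O
Why: Acid-catalysed acetal hydrolysis is fast for a dioxolane para to an alkoxy group and leaves the flavone and all aryl ethers untouched.

Step 9
Reactants: 17 2',6'-dihydroxy-4'-methoxyacetophenone
Product: 18 1-[2-hydroxy-4-methoxy-6-(methoxymethoxy)phenyl]ethanone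
Conditions: MOMCl (1.1 equiv), i-Pr2NEt, CH2Cl2, 0 °C to rt
Reagents that add atoms: chloromethyl methyl ether, COCCl
Why: O-Alkylation of the phenol stops after one MOM group because the remaining hydroxyl is held in a hydrogen bond to the ketone, and one free ortho-hydroxyl is harmless in step 10, so a second protection is saved.

Step 10
Reactants: 16 3-[5,7-dimethoxy-2-(4-methoxyphenyl)-4-oxo-4H-chromen-8-yl]-4-isopropoxybenzaldehyde; 18 1-[2-hydroxy-4-methoxy-6-(methoxymethoxy)phenyl]ethanone
Product: 20 (E)-1-[2-hydroxy-4-methoxy-6-(methoxymethoxy)phenyl]-3-{3-[5,7-dimethoxy-2-(4-methoxyphenyl)-4-oxo-4H-chromen-8-yl]-4-isopropoxyphenyl}prop-2-en-1-one, via aldol adduct 19 (not isolated)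
Conditions: KOH (50% aq.), EtOH–THF, 0 °C to rt; cold 1 M HCl to pH 5
Reagents that add atoms: none
Why: Claisen–Schmidt condensation (aldol addition, then E1cB loss of water) of the non-enolisable aldehyde 16 with the methyl ketone 18 gives the thermodynamically preferred (E)-enone, the fully etherified flavone tolerating hydroxide at room temperature and the chalcone staying open as its 2'-phenoxide.

Step 11
Reactants: 20 (E)-1-[2-hydroxy-4-methoxy-6-(methoxymethoxy)phenyl]-3-{3-[5,7-dimethoxy-2-(4-methoxyphenyl)-4-oxo-4H-chromen-8-yl]-4-isopropoxyphenyl}prop-2-en-1-one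
Product: 21 (E)-1-(2,6-dihydroxy-4-methoxyphenyl)-3-{4-hydroxy-3-[5-hydroxy-7-methoxy-2-(4-methoxyphenyl)-4-oxo-4H-chromen-8-yl]phenyl}prop-2-en-1-one
Conditions: BCl3 (8 equiv), CH2Cl2, −78 to 0 °C; ice-water, rapid cold work-up
Reagents that add atoms: none
Why: Lewis-acid ether cleavage with BCl3 removes the carbonyl-chelated flavone 5-O-methyl group, the secondary isopropyl ether and the MOM acetal but leaves the three unchelated aryl methyl ethers, while boron chelation of the 2'-oxygen and the ketone should hold the chalcone open until the cold quench.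

Step 12
Reactants: 21 (E)-1-(2,6-dihydroxy-4-methoxyphenyl)-3-{4-hydroxy-3-[5-hydroxy-7-methoxy-2-(4-methoxyphenyl)-4-oxo-4H-chromen-8-yl]phenyl}prop-2-en-1-one
Product: 22 target
Conditions: recombinant chalcone isomerase (EC 5.5.1.6, Medicago sativa gene expressed in E. coli), KH2PO4/K2HPO4 buffer pH 6.8, 10% DMSO, 15 °C; EtOAc extraction
Reagents that add atoms: none
Why: Enzymatic intramolecular oxa-Michael addition: the isomerase binds the 4-hydroxycinnamoyl-2',6'-dihydroxyaryl core that 21 shares with its natural substrate and delivers the 2'-oxyanion (either ortho hydroxyl, since the two interconvert by aryl–carbonyl rotation) to a single face of the enone β-carbon, which sets C2 as (2S), while near-neutral pH and low temperature keep the uncatalysed non-selective closure and later epimerisation slow.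

Compound list
1 | 3,5-dimethoxyphenol | COc1cc(O)cc(OC)c1 | starting material
2 | 3,5-dimethoxyphenyl N,N-diethylcarbamate | CCN(CC)C(=O)Oc1cc(OC)cc(OC)c1 | intermediate
3 | 3-bromo-4-hydroxybenzaldehyde | O=Cc1ccc(O)c(Br)c1 | starting material
4 | 3-bromo-4-isopropoxybenzaldehyde | CC(C)Oc1ccc(C=O)cc1Br | intermediate
5 | 2-(3-bromo-4-isopropoxyphenyl)-1,3-dioxolane | CC(C)Oc1ccc(C2OCCO2)cc1Br | intermediate
6 | [2-(diethylcarbamoyloxy)-4,6-dimethoxyphenyl]lithium | CCN(CC)C(=O)Oc1cc(OC)cc(OC)c1[Li] | intermediate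
7 | [2-(diethylcarbamoyloxy)-4,6-dimethoxyphenyl]zinc chloride | CCN(CC)C(=O)Oc1cc(OC)cc(OC)c1[Zn]Cl | intermediate
8 | 2-[5-(1,3-dioxolan-2-yl)-2-isopropoxyphenyl]-3,5-dimethoxyphenyl N,N-diethylcarbamate | CCN(CC)C(=O)Oc1cc(OC)cc(OC)c1-c1cc(C2OCCO2)ccc1OC(C)C | intermediate
9 | {3-[5-(1,3-dioxolan-2-yl)-2-isopropoxyphenyl]-2-(diethylcarbamoyloxy)-4,6-dimethoxyphenyl}lithium | CCN(CC)C(=O)Oc1c([Li])c(OC)cc(OC)c1-c1cc(C2OCCO2)ccc1OC(C)C | intermediate
10 | 2-[5-(1,3-dioxolan-2-yl)-2-isopropoxyphenyl]-6-iodo-3,5-dimethoxyphenyl N,N-diethylcarbamate | CCN(CC)C(=O)Oc1c(I)c(OC)cc(OC)c1-c1cc(C2OCCO2)ccc1OC(C)C | intermediate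
11 | 2-[5-(1,3-dioxolan-2-yl)-2-isopropoxyphenyl]-6-iodo-3,5-dimethoxyphenol | Oc1c(I)c(OC)cc(OC)c1-c1cc(C2OCCO2)ccc1OC(C)C | intermediate
12 | 4-ethynylanisole | COc1ccc(C#C)cc1 | starting material
13 | 1-{3-[5-(1,3-dioxolan-2-yl)-2-isopropoxyphenyl]-2-hydroxy-4,6-dimethoxyphenyl}-3-(4-methoxyphenyl)prop-2-yn-1-one | COc1ccc(C#CC(=O)c2c(O)c(-c3cc(C4OCCO4)ccc3OC(C)C)c(OC)cc2OC)cc1 | intermediate
14 | 3-(diethylamino)-1-{3-[5-(1,3-dioxolan-2-yl)-2-isopropoxyphenyl]-2-hydroxy-4,6-dimethoxyphenyl}-3-(4-methoxyphenyl)prop-2-en-1-one (push–pull alkene, geometry not fixed) | CCN(CC)C(=CC(=O)c1c(O)c(-c2cc(C3OCCO3)ccc2OC(C)C)c(OC)cc1OC)c1ccc(OC)cc1 | intermediate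
15 | 8-[5-(1,3-dioxolan-2-yl)-2-isopropoxyphenyl]-5,7-dimethoxy-2-(4-methoxyphenyl)-4H-chromen-4-one | COc1ccc(-c2cc(=O)c3c(OC)cc(OC)c(-c4cc(C5OCCO5)ccc4OC(C)C)c3o2)cc1 | intermediate
16 | 3-[5,7-dimethoxy-2-(4-methoxyphenyl)-4-oxo-4H-chromen-8-yl]-4-isopropoxybenzaldehyde | COc1ccc(-c2cc(=O)c3c(OC)cc(OC)c(-c4cc(C=O)ccc4OC(C)C)c3o2)cc1 | intermediate
17 | 2',6'-dihydroxy-4'-methoxyacetophenone | CC(=O)c1c(O)cc(OC)cc1O | starting material
18 | 1-[2-hydroxy-4-methoxy-6-(methoxymethoxy)phenyl]ethanone | CC(=O)c1c(O)cc(OC)cc1OCOC | intermediate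
19 | 3-hydroxy-1-[2-hydroxy-4-methoxy-6-(methoxymethoxy)phenyl]-3-{3-[5,7-dimethoxy-2-(4-methoxyphenyl)-4-oxo-4H-chromen-8-yl]-4-isopropoxyphenyl}propan-1-one (racemic) | COCOc1cc(OC)cc(O)c1C(=O)CC(O)c1ccc(OC(C)C)c(-c2c(OC)cc(OC)c3c(=O)cc(-c4ccc(OC)cc4)oc23)c1 | intermediate
20 | (E)-1-[2-hydroxy-4-methoxy-6-(methoxymethoxy)phenyl]-3-{3-[5,7-dimethoxy-2-(4-methoxyphenyl)-4-oxo-4H-chromen-8-yl]-4-isopropoxyphenyl}prop-2-en-1-one | COCOc1cc(OC)cc(O)c1C(=O)/C=C/c1ccc(OC(C)C)c(-c2c(OC)cc(OC)c3c(=O)cc(-c4ccc(OC)cc4)oc23)c1 | intermediate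
21 | (E)-1-(2,6-dihydroxy-4-methoxyphenyl)-3-{4-hydroxy-3-[5-hydroxy-7-methoxy-2-(4-methoxyphenyl)-4-oxo-4H-chromen-8-yl]phenyl}prop-2-en-1-one | COc1cc(O)c(C(=O)/C=C/c2ccc(O)c(-c3c(OC)cc(O)c4c(=O)cc(-c5ccc(OC)cc5)oc34)c2)c(O)c1 | intermediate
22 | 5-hydroxy-8-{2-hydroxy-5-[(2S)-5-hydroxy-7-methoxy-4-oxochroman-2-yl]phenyl}-7-methoxy-2-(4-methoxyphenyl)-4H-chromen-4-one | COc1ccc(-c2cc(=O)c3c(O)cc(OC)c(-c4cc([C@@H]5CC(=O)c6c(O)cc(OC)cc6O5)ccc4O)c3o2)cc1 | target

Total step count: 12.
Longest linear sequence: 10 steps (3 → 4 → 5 → 8 → 10 → 11 → 15 → 16 → 20 → 21 → 22, that is steps 2, 3, 4, 5, 6, 7, 8, 10, 11 and 12).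

Steps most likely to fail

Step 7.
- **Risk:** Oxidative addition into a C–I bond flanked by two oxygen substituents on an electron-rich ring may be slow. Alkynylation without uptake of CO, alkyne dimerisation or reductive loss of iodine could then compete.
- **Fallback:** It sets out from 11 and 12 and returns at 13, hence 15. The carbonyl carbon is brought in as a preformed acyl donor instead of CO.
- Alkyne 12 is deprotonated with n-BuLi (THF, −78 °C) and treated with N-methoxy-N-methylcarbamoyl chloride to give N-methoxy-3-(4-methoxyphenyl)-N-methylprop-2-ynamide F1.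
- Phenol 11 is converted with two equivalents of n-BuLi at −78 °C (deprotonation, then iodine–lithium exchange) into the lithium 2-lithiophenoxide of 11 F2.
- F2 adds to F1 (Weinreb ketone synthesis) and gives ynone 13 after work-up.
- Warming 13 in Et2NH closes it through 14 to 15.

Step 12.
- **Risk:** The bulky, poorly soluble substrate may bind weakly to the enzyme. The uncatalysed, non-selective ring closure would then take over and erode enantiopurity.
- **Fallback:** It sets out from 21 and returns at 22. The ring is closed without stereocontrol and the racemate is then resolved.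
- Chalcone 21 is cyclised with NaOAc in refluxing EtOH to racemic target F3.
- F3 is separated by preparative HPLC on an amylose tris(3,5-dimethylphenylcarbamate) phase into 22 and its (2R)-enantiomer F4.
- F4 is re-opened to 21 by brief treatment with cold concentrated aqueous KOH and rapid acidification, and is recycled.

Step 11.
- **Risk:** Three different ethers must fall in one operation on a closure-prone chalcone. Incomplete or unselective ether cleavage, or premature non-selective ring closure during the acidic quench, may occur.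
- **Fallback:** It sets out from 16 and returns at 21. The robust ethers are removed before the chalcone exists, so that only mild acetal cleavage remains at the end.
- Aldehyde 16 is treated with BCl3 (CH2Cl2, −78 to 0 °C) to give 4-hydroxy-3-[5-hydroxy-7-methoxy-2-(4-methoxyphenyl)-4-oxo-4H-chromen-8-yl]benzaldehyde F5.
- MOMCl/K2CO3 in acetone etherifies only the unchelated ring B phenol, giving 3-[5-hydroxy-7-methoxy-2-(4-methoxyphenyl)-4-oxo-4H-chromen-8-yl]-4-(methoxymethoxy)benzaldehyde F6.
- Claisen–Schmidt condensation of F6 with 18 (KOH, EtOH–THF) gives (E)-1-[2-hydroxy-4-methoxy-6-(methoxymethoxy)phenyl]-3-{3-[5-hydroxy-7-methoxy-2-(4-methoxyphenyl)-4-oxo-4H-chromen-8-yl]-4-(methoxymethoxy)phenyl}prop-2-en-1-one F7.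
- HCl in MeOH at room temperature removes both MOM groups of F7 to give 21.

Further compounds
F1 | step 7 | N-methoxy-3-(4-methoxyphenyl)-N-methylprop-2-ynamide | COc1ccc(C#CC(=O)N(C)OC)cc1
F2 | step 7 | lithium 2-lithiophenoxide of 11 | [Li]Oc1c([Li])c(OC)cc(OC)c1-c1cc(C2OCCO2)ccc1OC(C)C
F3 | step 12 | racemic target | COc1ccc(-c2cc(=O)c3c(O)cc(OC)c(-c4cc(C5CC(=O)c6c(O)cc(OC)cc6O5)ccc4O)c3o2)cc1
F4 | step 12 | (2R)-enantiomer of the target | COc1ccc(-c2cc(=O)c3c(O)cc(OC)c(-c4cc([C@H]5CC(=O)c6c(O)cc(OC)cc6O5)ccc4O)c3o2)cc1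
F5 | step 11 | 4-hydroxy-3-[5-hydroxy-7-methoxy-2-(4-methoxyphenyl)-4-oxo-4H-chromen-8-yl]benzaldehyde | COc1ccc(-c2cc(=O)c3c(O)cc(OC)c(-c4cc(C=O)ccc4O)c3o2)cc1
F6 | step 11 | 3-[5-hydroxy-7-methoxy-2-(4-methoxyphenyl)-4-oxo-4H-chromen-8-yl]-4-(methoxymethoxy)benzaldehyde | COCOc1ccc(C=O)cc1-c1c(OC)cc(O)c2c(=O)cc(-c3ccc(OC)cc3)oc12
F7 | step 11 | (E)-1-[2-hydroxy-4-methoxy-6-(methoxymethoxy)phenyl]-3-{3-[5-hydroxy-7-methoxy-2-(4-methoxyphenyl)-4-oxo-4H-chromen-8-yl]-4-(methoxymethoxy)phenyl}prop-2-en-1-one | COCOc1cc(OC)cc(O)c1C(=O)/C=C/c1ccc(OCOC)c(-c2c(OC)cc(O)c3c(=O)cc(-c4ccc(OC)cc4)oc23)c1
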